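**Plan**
1. The last cut removes the two MOM ethers of ring B. Ring A (C1 prenyl, C2 OH, C3 H, C4 OH, C5 CHO, C6 aroyl) is then opened at C1–C6 and C4–C5.
2. This works because C1–C4 of ring A carry the oxidation pattern of a γ-prenylated acetoacetate (a 1-methoxy-1,3-bis(silyloxy)diene), and C5/C6 carry two carbonyl groups, as in an alkyne flanked by formyl and aroyl.
3. The aroyl ynal is cut at the carbinol–alkyne bond into a ring B benzaldehyde and propargyl alcohol. The aldehyde comes from orcinol by chlorination, MOM protection and ortho-lithiation/formylation.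
4. Forward: the diene branch (steps 1–3) and the ynal branch (steps 4–8) meet in a Diels–Alder benzannulation (step 9) that builds ring A, the only ring made. Ring B is bought as orcinol, and step 10 frees its phenols.
5. Stereochemistry: the target has no stereocentre and no stereogenic alkene. The carbinol centre of 15 and the two sp3 centres of the cycloadduct are racemic and transient; the 3Z geometry of the diene serves reactivity only.

Key step: step 9

Remark: 4-chloroorcinol is made rather than bought, and silyl enol ether 5 is drawn as the 2E isomer expected with an amine base, which is immaterial because that double bond becomes a single bond in step 3.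

**Step 1**
Reactants: 1 methyl acetoacetate; 2 prenyl bromide
Product: 4 methyl 7-methyl-3-oxooct-6-enoate, via acetoacetate dianion 3 (not isolated)
Conditions: NaH, THF, 0 °C; n-BuLi, 0 °C; then 2, 0 °C to rt; dilute aq. HCl quench
Reagents that add atoms: none
Why: γ-Alkylation of a β-keto ester dianion, in which the more basic terminal carbanion of the sodium lithium bis-enolate displaces bromide from the primary allylic bromide (SN2).

**Step 2**
Reactants: 4 methyl 7-methyl-3-oxooct-6-enoate
Product: 5 methyl (2E)-7-methyl-3-(trimethylsilyloxy)octa-2,6-dienoate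
Conditions: TMSCl, Et3N, hexane, rt
Reagents that add atoms: chlorotrimethylsilane, C[Si](C)(C)Cl
Why: O-Silylation of the enolised β-keto ester (silyl enol ether formation) under amine base should give the conjugated silyl enol ether without touching the prenyl alkene.

**Step 3**
Reactants: 5 methyl (2E)-7-methyl-3-(trimethylsilyloxy)octa-2,6-dienoate
Product: 7 (1Z,3Z)-1-methoxy-7-methyl-1,3-bis(trimethylsilyloxy)octa-1,3,6-triene, via lithium dienolate 6 (not isolated)
Conditions: LiN(i-Pr)2, THF, −78 °C; TMSCl, −78 °C to rt; non-aqueous work-up (hexane, filtration)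
Reagents that add atoms: chlorotrimethylsilane, C[Si](C)(C)Cl
Why: Vinylogous (γ) deprotonation of the β-silyloxy enoate and O-silylation of the ester dienolate (silyl ketene acetal formation) is the standard entry to 1-alkoxy-1,3-bis(silyloxy)dienes, and should place the prenyl-bearing chain trans to C2 (3Z) as an s-cis diene requires.

**Step 4**
Reactants: 8 orcinol
Product: 9 4-chloro-5-methylbenzene-1,3-diol
Conditions: SO2Cl2 (1.0 equiv), Et2O, 0 °C to rt
Reagents that add atoms: sulfuryl chloride, O=S(=O)(Cl)Cl
Why: Electrophilic aromatic chlorination of the resorcinol is expected mainly at C4 (para to one hydroxyl, ortho to the other), and one equivalent of reagent limits dichlorination.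

**Step 5**
Reactants: 9 4-chloro-5-methylbenzene-1,3-diol
Product: 10 2-chloro-1,5-bis(methoxymethoxy)-3-methylbenzene
Conditions: MOMCl, i-Pr2NEt, CH2Cl2, 0 °C to rt
Reagents that add atoms: chloromethyl methyl ether, COCCl
Why: O-Alkylation of both phenols (Williamson-type acetal ether formation) installs groups that direct the lithiation of step 6, tolerate organolithiums, MnO2 and the cycloaddition, and keep the phenols from adding to the later ynone.

**Step 6**
Reactants: 10 2-chloro-1,5-bis(methoxymethoxy)-3-methylbenzene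
Product: 12 3-chloro-2,6-bis(methoxymethoxy)-4-methylbenzaldehyde, via aryllithium 11 (not isolated)
Conditions: n-BuLi, THF, 0 °C; DMF, 0 °C to rt; H2O
Reagents that add atoms: N,N-dimethylformamide, CN(C)C=O
Why: Directed ortho-metalation occurs at the only ring position flanked by two MOM-oxy groups, and formylation with DMF follows; no hydrogen lies ortho to chlorine, so no aryne can form.

**Step 7**
Reactants: 12 3-chloro-2,6-bis(methoxymethoxy)-4-methylbenzaldehyde; 13 propargyl alcohol
Product: 15 1-[3-chloro-2,6-bis(methoxymethoxy)-4-methylphenyl]but-2-yne-1,4-diol (racemic), via dilithiated propargyl alcohol 14 (not isolated)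
Conditions: 13, n-BuLi (2 equiv per 13), THF, −78 to −20 °C; then 12, −78 °C to rt; H2O
Reagents that add atoms: none
Why: 1,2-Addition of the lithium acetylide to the aldehyde gives the propargylic carbinol; its new stereocentre is set without control and is erased in step 8.

**Step 8**
Reactants: 15 1-[3-chloro-2,6-bis(methoxymethoxy)-4-methylphenyl]but-2-yne-1,4-diol
Product: 17 4-[3-chloro-2,6-bis(methoxymethoxy)-4-methylphenyl]-4-oxobut-2-ynal, via hydroxy ynal 16 (not isolated)
Conditions: activated MnO2 (excess), CH2Cl2, rt; filtration through Celite; solution used at once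
Reagents that add atoms: none
Why: Both hydroxyls are propargylic (one also benzylic), the alcohol class that MnO2 oxidises selectively under neutral, water-free conditions, so the sensitive keto ynal needs only a filtration before use.

**Step 9**
Reactants: 7 (1Z,3Z)-1-methoxy-7-methyl-1,3-bis(trimethylsilyloxy)octa-1,3,6-triene; 17 4-[3-chloro-2,6-bis(methoxymethoxy)-4-methylphenyl]-4-oxobut-2-ynal
Product: 20 2-[3-chloro-2,6-bis(methoxymethoxy)-4-methylbenzoyl]-4,6-dihydroxy-3-(3-methylbut-2-enyl)benzaldehyde, via cycloadduct 18 (not isolated), via aryl silyl ether 19 (not isolated)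
Conditions: 7 (1.5 equiv), CH2Cl2/toluene, −40 °C to rt; then 10% aq. citric acid, THF, rt
Reagents that add atoms: none
Why: The electron-rich diene 7 and the doubly activated alkyne 17 should combine in an asynchronous normal-electron-demand Diels–Alder reaction in which the prenyl-bearing, most nucleophilic diene terminus bonds to the alkyne carbon β to the formyl group (C1–C6) and the ketene-acetal terminus bonds to the formyl-bearing carbon (C4–C5). Ring A is thus closed by an intermolecular [4+2] cycloaddition to cyclohexa-1,4-diene 18, whose mixed methyl trimethylsilyl ketal collapses with loss of methoxytrimethylsilane to a dienone that tautomerises to phenol 19, and mild acid then hydrolyses the remaining aryl silyl ether. The closest known reaction type is the benzannulation of 1-alkoxy-1,3-bis(silyloxy)dienes with acetylenic esters and ketones to give resorcinol derivatives. The two sp3 centres of 18 (methoxy and prenyl cis through suprafacial addition, racemic) are erased on aromatisation, so no stereocontrol is needed. The step needs regio- and chemoselectivity: the formyl group must outrank the aroyl group as directing acceptor, and its carbonyl carbon must not be attacked. An aldehyde is the better conjugate acceptor than a ketone, the fully substituted ketene-acetal terminus avoids the alkyne carbon that carries the bulky 2,6-disubstituted aroyl group so that steric and electronic preferences coincide, and the absence of any Lewis acid disfavours addition of the diene to the C=O group.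

**Step 10**
Reactants: 20 2-[3-chloro-2,6-bis(methoxymethoxy)-4-methylbenzoyl]-4,6-dihydroxy-3-(3-methylbut-2-enyl)benzaldehyde
Product: 21 pestalone E
Conditions: 3 M aq. HCl, MeOH, rt
Reagents that add atoms: none
Why: Acid-catalysed acetal cleavage removes both MOM ethers, methanol trapping the formaldehyde unit as dimethoxymethane; room temperature and short exposure are chosen because an ortho-prenylphenol is expected to cyclise to a chroman only under more forcing acid.

**Compound list**
1 | methyl acetoacetate | COC(=O)CC(C)=O | starting material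
2 | prenyl bromide (1-bromo-3-methylbut-2-ene) | CC(C)=CCBr | starting material
3 | sodium lithium bis-enolate (dianion) of methyl acetoacetate, not isolated | [Na+].[Li+].COC([O-])=CC(=C)[O-] | intermediate
4 | methyl 7-methyl-3-oxooct-6-enoate | COC(=O)CC(=O)CCC=C(C)C | intermediate
5 | methyl (2E)-7-methyl-3-(trimethylsilyloxy)octa-2,6-dienoate | COC(=O)/C=C(/O[Si](C)(C)C)CCC=C(C)C | intermediate
6 | lithium (1E,3Z)-1-methoxy-7-methyl-3-(trimethylsilyloxy)octa-1,3,6-trien-1-olate, not isolated | [Li+].CO/C([O-])=C/C(O[Si](C)(C)C)=C/CC=C(C)C | intermediate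
7 | (1Z,3Z)-1-methoxy-7-methyl-1,3-bis(trimethylsilyloxy)octa-1,3,6-triene | CO/C(O[Si](C)(C)C)=C/C(O[Si](C)(C)C)=C/CC=C(C)C | intermediate
8 | orcinol (5-methylbenzene-1,3-diol) | Cc1cc(O)cc(O)c1 | starting material
9 | 4-chloro-5-methylbenzene-1,3-diol | Cc1cc(O)cc(O)c1Cl | intermediate
10 | 2-chloro-1,5-bis(methoxymethoxy)-3-methylbenzene | COCOc1cc(C)c(Cl)c(OCOC)c1 | intermediate
11 | [3-chloro-2,6-bis(methoxymethoxy)-4-methylphenyl]lithium, not isolated | [Li]c1c(OCOC)cc(C)c(Cl)c1OCOC | intermediate
12 | 3-chloro-2,6-bis(methoxymethoxy)-4-methylbenzaldehyde | O=Cc1c(OCOC)cc(C)c(Cl)c1OCOC | intermediate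
13 | propargyl alcohol (prop-2-yn-1-ol) | C#CCO | starting material
14 | dilithiated propargyl alcohol (lithium 3-lithioprop-2-yn-1-olate), not isolated | [Li]C#CC[O-].[Li+] | intermediate
15 | 1-[3-chloro-2,6-bis(methoxymethoxy)-4-methylphenyl]but-2-yne-1,4-diol, racemic | OCC#CC(O)c1c(OCOC)cc(C)c(Cl)c1OCOC | intermediate
16 | 4-[3-chloro-2,6-bis(methoxymethoxy)-4-methylphenyl]-4-hydroxybut-2-ynal, racemic, not isolated (the less hindered primary carbinol is expected to be oxidised first) | O=CC#CC(O)c1c(OCOC)cc(C)c(Cl)c1OCOC | intermediate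
17 | 4-[3-chloro-2,6-bis(methoxymethoxy)-4-methylphenyl]-4-oxobut-2-ynal | O=CC#CC(=O)c1c(OCOC)cc(C)c(Cl)c1OCOC | intermediate
18 | 2-[3-chloro-2,6-bis(methoxymethoxy)-4-methylbenzoyl]-6-methoxy-3-(3-methylbut-2-enyl)-4,6-bis(trimethylsilyloxy)cyclohexa-1,4-diene-1-carbaldehyde, racemic, methoxy and prenyl cis, one enantiomer drawn, not isolated | CO[C@]1(O[Si](C)(C)C)C=C(O[Si](C)(C)C)[C@H](CC=C(C)C)C(C(=O)c2c(OCOC)cc(C)c(Cl)c2OCOC)=C1C=O | intermediate
19 | 2-[3-chloro-2,6-bis(methoxymethoxy)-4-methylbenzoyl]-6-hydroxy-3-(3-methylbut-2-enyl)-4-(trimethylsilyloxy)benzaldehyde, not isolated | CC(C)=CCc1c(O[Si](C)(C)C)cc(O)c(C=O)c1C(=O)c1c(OCOC)cc(C)c(Cl)c1OCOC | intermediate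
20 | 2-[3-chloro-2,6-bis(methoxymethoxy)-4-methylbenzoyl]-4,6-dihydroxy-3-(3-methylbut-2-enyl)benzaldehyde | CC(C)=CCc1c(O)cc(O)c(C=O)c1C(=O)c1c(OCOC)cc(C)c(Cl)c1OCOC | intermediate
21 | pestalone E, 2-(3-chloro-2,6-dihydroxy-4-methylbenzoyl)-4,6-dihydroxy-3-(3-methylbut-2-enyl)benzaldehyde | CC(C)=CCc1c(O)cc(O)c(C=O)c1C(=O)c1c(O)cc(C)c(Cl)c1O | target

**Totals**
Total step count: 10. Longest linear sequence: 7 steps (steps 4–10, from orcinol).

**Steps most likely to fail**

1. Step 9. The addition may take the reverse orientation, with the prenyl-bearing diene terminus bonding to the formyl-bearing alkyne carbon. The diene may also add to the aldehyde carbonyl, or the doubly activated alkyne may oligomerise. The fallback sets out from 15 and returns at 20; it keeps the same ring-forming cycloaddition but holds the aroyl carbon at the carbinol level, so that the formyl group is the only activating group.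
 - Only the primary carbinol of 15 is oxidised (catalytic TEMPO, PhI(OAc)2, CH2Cl2) to hydroxy ynal 16, which is now isolated.
 - Silylation (TMSCl, Et3N) gives 4-[3-chloro-2,6-bis(methoxymethoxy)-4-methylphenyl]-4-(trimethylsilyloxy)but-2-ynal F1.
 - Cycloaddition with 7 and citric acid work-up as in step 9 should give, with unambiguous orientation, 2-{[3-chloro-2,6-bis(methoxymethoxy)-4-methylphenyl](hydroxy)methyl}-4,6-dihydroxy-3-(3-methylbut-2-enyl)benzaldehyde F2, which may rest as its cyclic lactol.
 - Direct oxidation of such a lactol would lead to a phthalide, so the aldehyde is masked first: 1,1-dimethylhydrazine (EtOH, rt) opens it to the (E)-N,N-dimethylhydrazone of the hydroxy aldehyde F3.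
 - MnO2 (CH2Cl2) oxidises the benzhydrol to the (E)-N,N-dimethylhydrazone of the keto aldehyde F4.
 - CuCl2 in pH 7 buffered aqueous THF hydrolyses the hydrazone and returns 20.

2. Step 8. The keto ynal may decompose (hydration, conjugate addition, polymerisation) on the oxidant while the slower oxidation of the hindered secondary carbinol is still running, or the oxidation may stall half-way. The fallback sets out from 12 and returns at 17; it introduces the two carbonyl groups one at a time from an orthogonally protected alkyne.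
 - Lithiated tert-butyldimethyl(prop-2-ynyloxy)silane (n-BuLi, THF, −78 °C) adds to 12 to give 4-(tert-butyldimethylsilyloxy)-1-[3-chloro-2,6-bis(methoxymethoxy)-4-methylphenyl]but-2-yn-1-ol F5.
 - MnO2 gives the purifiable ynone 4-(tert-butyldimethylsilyloxy)-1-[3-chloro-2,6-bis(methoxymethoxy)-4-methylphenyl]but-2-yn-1-one F6.
 - HF·pyridine (THF/pyridine, 0 °C) frees 1-[3-chloro-2,6-bis(methoxymethoxy)-4-methylphenyl]-4-hydroxybut-2-yn-1-one F7.
 - One fast oxidation with Dess–Martin periodinane (CH2Cl2, 0 °C) gives 17 immediately before the cycloaddition.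

3. Step 10. Acid may cyclise the ortho-prenylphenol to a chroman, add HCl or methanol across the prenyl alkene, or acetalise the keto aldehyde. The fallback sets out from 12 and returns at 21; it exchanges the MOM ethers for allyl ethers before any acid-sensitive group exists, so that the final deprotection is neutral.
 - HCl in MeOH converts 12 into 3-chloro-2,6-dihydroxy-4-methylbenzaldehyde F8.
 - Allyl bromide and K2CO3 in DMF give 3-chloro-4-methyl-2,6-bis(prop-2-enyloxy)benzaldehyde F9.
 - The conditions of steps 7, 8 and 9 then give in turn 1-[3-chloro-4-methyl-2,6-bis(prop-2-enyloxy)phenyl]but-2-yne-1,4-diol F10, 4-[3-chloro-4-methyl-2,6-bis(prop-2-enyloxy)phenyl]-4-oxobut-2-ynal F11, and 2-[3-chloro-4-methyl-2,6-bis(prop-2-enyloxy)benzoyl]-4,6-dihydroxy-3-(3-methylbut-2-enyl)benzaldehyde F12.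
 - Deallylation with Pd(PPh3)4 (zerovalent palladium) and sodium p-toluenesulfinate in THF/MeOH at rt gives 21.

**Further compounds**
F1 | step 9 | 4-[3-chloro-2,6-bis(methoxymethoxy)-4-methylphenyl]-4-(trimethylsilyloxy)but-2-ynal, racemic | O=CC#CC(O[Si](C)(C)C)c1c(OCOC)cc(C)c(Cl)c1OCOC
F2 | step 9 | 2-{[3-chloro-2,6-bis(methoxymethoxy)-4-methylphenyl](hydroxy)methyl}-4,6-dihydroxy-3-(3-methylbut-2-enyl)benzaldehyde, racemic | CC(C)=CCc1c(O)cc(O)c(C=O)c1C(O)c1c(OCOC)cc(C)c(Cl)c1OCOC
F3 | step 9 | (E)-N,N-dimethylhydrazone of F2, racemic | CC(C)=CCc1c(O)cc(O)c(/C=N/N(C)C)c1C(O)c1c(OCOC)cc(C)c(Cl)c1OCOC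
F4 | step 9 | (E)-N,N-dimethylhydrazone of 20 | CC(C)=CCc1c(O)cc(O)c(/C=N/N(C)C)c1C(=O)c1c(OCOC)cc(C)c(Cl)c1OCOC
F5 | step 8 | 4-(tert-butyldimethylsilyloxy)-1-[3-chloro-2,6-bis(methoxymethoxy)-4-methylphenyl]but-2-yn-1-ol, racemic | CC(C)(C)[Si](C)(C)OCC#CC(O)c1c(OCOC)cc(C)c(Cl)c1OCOC
F6 | step 8 | 4-(tert-butyldimethylsilyloxy)-1-[3-chloro-2,6-bis(methoxymethoxy)-4-methylphenyl]but-2-yn-1-one | CC(C)(C)[Si](C)(C)OCC#CC(=O)c1c(OCOC)cc(C)c(Cl)c1OCOC
F7 | step 8 | 1-[3-chloro-2,6-bis(methoxymethoxy)-4-methylphenyl]-4-hydroxybut-2-yn-1-one | OCC#CC(=O)c1c(OCOC)cc(C)c(Cl)c1OCOC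
F8 | step 10 | 3-chloro-2,6-dihydroxy-4-methylbenzaldehyde | O=Cc1c(O)cc(C)c(Cl)c1O
F9 | step 10 | 3-chloro-4-methyl-2,6-bis(prop-2-enyloxy)benzaldehyde | O=Cc1c(OCC=C)cc(C)c(Cl)c1OCC=C
F10 | step 10 | 1-[3-chloro-4-methyl-2,6-bis(prop-2-enyloxy)phenyl]but-2-yne-1,4-diol, racemic | OCC#CC(O)c1c(OCC=C)cc(C)c(Cl)c1OCC=C
F11 | step 10 | 4-[3-chloro-4-methyl-2,6-bis(prop-2-enyloxy)phenyl]-4-oxobut-2-ynal | O=CC#CC(=O)c1c(OCC=C)cc(C)c(Cl)c1OCC=C
F12 | step 10 | 2-[3-chloro-4-methyl-2,6-bis(prop-2-enyloxy)benzoyl]-4,6-dihydroxy-3-(3-methylbut-2-enyl)benzaldehyde | CC(C)=CCc1c(O)cc(O)c(C=O)c1C(=O)c1c(OCC=C)cc(C)c(Cl)c1OCC=C
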